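## Retrosynthetic overview

1. The C3=C4–C5=O enone comes from Saegusa–Ito oxidation of a regiodefined C4=C5 silyl enol ether. The azonane is closed just before that by N–C9 alkylation of the formamide.
2. The C3–C4 bond comes from a B-alkyl Suzuki coupling of a C4 enol triflate with hydroborated N-allylformamide.
3. The C15 tertiary acetate comes from anti iodoacetoxylation and deiodination of the Diels–Alder olefin.
4. Key step: an endo, "ortho" Diels–Alder reaction of (S)-5-silyloxy-2-(3-chloropropyl)cyclopentenone with (E)-1-acetoxy-3-methylbutadiene. It builds the six-membered ring and sets C7, C12 (quaternary) and C13.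
5. The dienophile comes from (S)-α-hydroxy-γ-butyrolactone by phosphonate acylation and intramolecular HWE. Ring order: cyclopentenone, then cyclohexene, then azonane.

Assumption: (S)-α-hydroxy-γ-butyrolactone (sold from the L-malic acid pool) and N-allylformamide are bought.

Labels follow the Lycopodium numbering: N–C1–C2–C3=C4–C5(=O)–C6–C7(H)–C8–C15(Me,OAc)–C14–C13(OAc)–C12–C11–C10–C9–N. C12 is also bonded to C4 and C7.

## Route

Step 1
Reactants: 1 1-bromo-4-chlorobutane; 2 triethyl phosphite
Product: 3 diethyl (4-chlorobutyl)phosphonate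
Conditions: neat, 1 (3 equiv), 150 °C, EtBr distilled off
Reagents that add atoms: none
Why: Michaelis–Arbuzov reaction in which the bromide end reacts far faster than the chloride, so the chloride survives as the later C9 leaving group.

Step 2
Reactants: 4 (S)-3-hydroxydihydrofuran-2(3H)-one
Product: 5 (S)-3-(tert-butyldimethylsilyloxy)dihydrofuran-2(3H)-one
Conditions: TBSCl, imidazole, DMF, 0 °C to rt
Reagents that add atoms: tert-butyldimethylsilyl chloride, CC(C)(C)[Si](C)(C)Cl
Why: Silyl ether formation on oxygen only, so the bought stereocentre (future C5) is untouched and gains the bulk that later steers the cycloaddition.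

Step 3
Reactants: 5 (S)-3-(tert-butyldimethylsilyloxy)dihydrofuran-2(3H)-one; 3 diethyl (4-chlorobutyl)phosphonate
Product: 6 diethyl [(6S)-6-(tert-butyldimethylsilyloxy)-1-chloro-8-hydroxy-5-oxooctan-4-yl]phosphonate (epimers at the P-bearing carbon)
Conditions: 3 (2.2 equiv), n-BuLi (2.1 equiv), THF, −78 °C; then 5, −78 °C; sat. NH4Cl at −78 °C
Reagents that add atoms: none
Why: Acylation of the α-lithiated phosphonate by the lactone (Claisen-type β-ketophosphonate synthesis); the second equivalent deprotonates the product, which stops over-addition, and the cold quench avoids enolisation of the silyloxy centre and silyl migration.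

Step 4
Reactants: 6 diethyl [(6S)-6-(tert-butyldimethylsilyloxy)-1-chloro-8-hydroxy-5-oxooctan-4-yl]phosphonate
Product: 8 (5S)-5-(tert-butyldimethylsilyloxy)-2-(3-chloropropyl)cyclopent-2-en-1-one, via keto aldehyde phosphonate 7 (not isolated)
Conditions: DMP, CH2Cl2, 0 °C to rt; then LiCl, i-Pr2NEt, MeCN, 0 °C to rt
Reagents that add atoms: none
Why: Dess–Martin oxidation followed by an intramolecular Horner–Wadsworth–Emmons reaction under Masamune–Roush conditions, where fast five-ring closure with a weak base outruns β-elimination of the silyloxy group and epimerisation at C5.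

Step 5
Reactants: 9 3-methylbut-2-enal
Product: 10 (1E)-3-methylbuta-1,3-dien-1-yl acetate
Conditions: isopropenyl acetate, p-TsOH (cat.), reflux, acetone distilled off
Reagents that add atoms: isopropenyl acetate, CC(=C)OC(C)=O
Why: Acid-catalysed dienol acetate formation by enol-ester exchange; the s-trans enal gives mainly the E-dienyl acetate, and the minor Z isomer cannot reach the s-cis form and stays inert in step 6.

Step 6
Reactants: 8 (5S)-5-(tert-butyldimethylsilyloxy)-2-(3-chloropropyl)cyclopent-2-en-1-one; 10 (1E)-3-methylbuta-1,3-dien-1-yl acetate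
Product: 11 (2S,3aS,7S,7aR)-2-(tert-butyldimethylsilyloxy)-7a-(3-chloropropyl)-5-methyl-1-oxo-2,3,3a,4,7,7a-hexahydro-1H-inden-7-yl acetate (cis-fused; OAc cis to the C4 carbonyl carbon; OTBS on the convex face)
Conditions: EtAlCl2 (1.1 equiv), 10 (3 equiv), CH2Cl2, −40 to 0 °C; cold 1 M HCl quench
Reagents that add atoms: none
Why: Lewis acid-promoted Diels–Alder reaction in which the nucleophilic CH2 terminus (C8) bonds to the enone β-carbon C7 (ortho rule), and the diene adds endo and anti to the C5 silyloxy group that lies beneath it in the endo transition state, which sets the cis C7/C12 fusion, the C12 quaternary centre and C13-OAc cis to C4 in one step.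

Step 7
Reactants: 11 Diels–Alder adduct
Product: 12 (2S,3aR,5S,6S,7R,7aR)-2-(tert-butyldimethylsilyloxy)-7a-(3-chloropropyl)-6-iodo-5-methyl-1-oxooctahydro-1H-indene-5,7-diyl diacetate
Conditions: NIS, AcOH/CH2Cl2 (1:1), 0 °C to rt, dark
Reagents that add atoms: N-iodosuccinimide, O=C1CCC(=O)N1I; acetic acid, CC(=O)O
Why: Electrophilic anti iodoacetoxylation in which I+ takes the face opposite the C13 acetate and the cyclopentanone ring, and acetate opens the iodonium ion at the tertiary carbon from the other face (Markovnikov), placing C15-OAc cis to C13-OAc.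

Step 8
Reactants: 12 iodo diacetate
Product: 13 (2S,3aR,5S,7S,7aR)-2-(tert-butyldimethylsilyloxy)-7a-(3-chloropropyl)-5-methyl-1-oxooctahydro-1H-indene-5,7-diyl diacetate
Conditions: n-Bu3SnH (1.5 equiv, 0.5 M), AIBN (cat.), PhMe, 80 °C
Reagents that add atoms: none
Why: Radical-chain tin hydride dehalogenation in which concentrated stannane quenches the secondary C14 radical faster than any 1,2-acyloxy shift, the primary chloride is left alone and no stereocentre is touched.

Step 9
Reactants: 13 keto diacetate
Product: 14 (3aR,4S,6S,7aS)-2-(tert-butyldimethylsilyloxy)-3a-(3-chloropropyl)-6-methyl-3-(trifluoromethylsulfonyloxy)-3a,4,5,6,7,7a-hexahydro-1H-indene-4,6-diyl diacetate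
Conditions: Comins' reagent, then KHMDS added dropwise, THF, −78 °C; sat. NH4Cl
Reagents that add atoms: N-(5-chloropyridin-2-yl)bis(trifluoromethanesulfonimide), O=S(=O)(N(c1ccc(Cl)cn1)S(=O)(=O)C(F)(F)F)C(F)(F)F
Why: Kinetic enolisation and O-triflation (enol triflate formation) where C5-H is the only enolisable position because C12 is quaternary; the in situ trap keeps the enolate away from the acetates, and the C5 stereocentre is erased after it has done its work.

Step 10
Reactants: 14 enol triflate; 15 N-allylformamide
Product: 17 (3aS,4S,6S,7aS)-2-(tert-butyldimethylsilyloxy)-3a-(3-chloropropyl)-3-(3-formamidopropyl)-6-methyl-3a,4,5,6,7,7a-hexahydro-1H-indene-4,6-diyl diacetate, via B-(3-formamidopropyl)-9-BBN 16 (not isolated)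
Conditions: 15, 9-BBN-H, THF, 0 °C to rt; then 14, Pd(dppf)Cl2 (10 mol %), AsPh3, Cs2CO3, DMF/H2O, rt to 50 °C
Reagents that add atoms: none
Why: Anti-Markovnikov hydroboration followed by B-alkyl Suzuki–Miyaura coupling brings in C1–C3 and the formylated nitrogen in one operation and leaves the C4=C5 silyl enol ether regiodefined; acetates and the alkyl chloride tolerate these conditions.

Step 11
Reactants: 17 chloro formamide
Product: 19 tricyclic silyl enol ether (7S,12S,13S,15S): the target skeleton with C4=C5(OTBS) and C3H2 in place of the enone, via primary iodide 18 (not isolated)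
Conditions: NaI, acetone, reflux; concentrate; then KHMDS (1.1 equiv), THF, 0.003 M, 0 °C to rt
Reagents that add atoms: none
Why: Finkelstein exchange followed by intramolecular SN2 N-alkylation of the formamide anion at high dilution; the two three-carbon arms sit on the neighbouring atoms C4 and C12, so the nine-membered ring closes, only the N–H is deprotonated and no stereocentre is involved.

Step 12
Reactants: 19 tricyclic silyl enol ether
Product: 20 target CNP0137427.1
Conditions: Pd(OAc)2 (1.2 equiv), MeCN, 40 °C
Reagents that add atoms: none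
Why: Saegusa–Ito oxidation in which the palladium enolate at C4 can only β-hydride eliminate towards C3 because C12 is quaternary, and the nine-membered ring allows only the in-ring cis olefin, which is the (E)-enone of the target.

## Compound list

1 | 1-bromo-4-chlorobutane | ClCCCCBr | starting material
2 | triethyl phosphite | CCOP(OCC)OCC | starting material
3 | diethyl (4-chlorobutyl)phosphonate | CCOP(=O)(OCC)CCCCCl | intermediate
4 | (S)-3-hydroxydihydrofuran-2(3H)-one | O=C1OCC[C@@H]1O | starting material
5 | (S)-3-(tert-butyldimethylsilyloxy)dihydrofuran-2(3H)-one | O=C1OCC[C@@H]1O[Si](C)(C)C(C)(C)C | intermediate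
6 | diethyl [(6S)-6-(tert-butyldimethylsilyloxy)-1-chloro-8-hydroxy-5-oxooctan-4-yl]phosphonate | CCOP(=O)(OCC)C(CCCCl)C(=O)[C@H](CCO)O[Si](C)(C)C(C)(C)C | intermediate
7 | diethyl [(6S)-6-(tert-butyldimethylsilyloxy)-1-chloro-5,8-dioxooctan-4-yl]phosphonate (not isolated) | CCOP(=O)(OCC)C(CCCCl)C(=O)[C@H](CC=O)O[Si](C)(C)C(C)(C)C | intermediate
8 | (5S)-5-(tert-butyldimethylsilyloxy)-2-(3-chloropropyl)cyclopent-2-en-1-one | ClCCCC1=CC[C@H](O[Si](C)(C)C(C)(C)C)C1=O | intermediate
9 | 3-methylbut-2-enal | CC(C)=CC=O | starting material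
10 | (1E)-3-methylbuta-1,3-dien-1-yl acetate | CC(=O)O/C=C/C(C)=C | intermediate
11 | Diels–Alder adduct (2S,3aS,7S,7aR) | CC(=O)O[C@H]1C=C(C)C[C@H]2C[C@H](O[Si](C)(C)C(C)(C)C)C(=O)[C@]21CCCCl | intermediate
12 | C14-iodo C13,C15-diacetate | CC(=O)O[C@H]1[C@H](I)[C@@](C)(OC(C)=O)C[C@H]2C[C@H](O[Si](C)(C)C(C)(C)C)C(=O)[C@]21CCCCl | intermediate
13 | C4-keto C13,C15-diacetate | CC(=O)O[C@H]1C[C@@](C)(OC(C)=O)C[C@H]2C[C@H](O[Si](C)(C)C(C)(C)C)C(=O)[C@]21CCCCl | intermediate
14 | C4 enol triflate with C5 silyloxy group | CC(=O)O[C@H]1C[C@@](C)(OC(C)=O)C[C@H]2CC(O[Si](C)(C)C(C)(C)C)=C(OS(=O)(=O)C(F)(F)F)[C@]21CCCCl | intermediate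
15 | N-allylformamide | C=CCNC=O | starting material
16 | B-(3-formamidopropyl)-9-borabicyclo[3.3.1]nonane (not isolated) | O=CNCCCB1C2CCCC1CCC2 | intermediate
17 | C4-(3-formamidopropyl) silyl enol ether with C9 chloride | CC(=O)O[C@H]1C[C@@](C)(OC(C)=O)C[C@H]2CC(O[Si](C)(C)C(C)(C)C)=C(CCCNC=O)[C@]21CCCCl | intermediate
18 | C9 iodide analogue of 17 (not isolated) | CC(=O)O[C@H]1C[C@@](C)(OC(C)=O)C[C@H]2CC(O[Si](C)(C)C(C)(C)C)=C(CCCNC=O)[C@]21CCCI | intermediate
19 | tricyclic N-formyl azonane silyl enol ether | CC(=O)O[C@H]1C[C@@](C)(OC(C)=O)C[C@H]2CC(O[Si](C)(C)C(C)(C)C)=C3CCCN(C=O)CCC[C@@]321 | intermediate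
20 | CNP0137427.1 (7S,12S,13S,15S,3E) | CC(=O)O[C@H]1C[C@@](C)(OC(C)=O)C[C@H]2CC(=O)/C3=C/CCN(C=O)CCC[C@@]321 | target

## Step count and risks

Total steps: 12.
Longest linear sequence: 10 (4 → 5 → 6 → 8 → 11 → 12 → 13 → 14 → 17 → 19 → 20).

**Most likely to fail, first: step 6.** A 2-alkylcyclopentenone is a poor dienophile, and the dienyl acetate is only moderately electron-rich and sensitive to the Lewis acid. The fallback sets out from 8 and 9 and returns at 11, and it changes the four-carbon partner and the bond-forming manifold.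
- Compound 9 is silylated (TMSCl, Et3N, cat. ZnCl2) to (E)-3-methyl-1-(trimethylsilyloxy)buta-1,3-diene F1.
- F1 is combined with 8 under catalytic Tf2NH at −78 °C. The ring can close in concert or stepwise, by a vinylogous Mukaiyama–Michael addition at C7 and then aldol closure at C12. This gives the C13 trimethylsilyl ether adduct F2.
- Citric acid in MeOH removes only the labile allylic TMS group and gives the C13 alcohol F3.
- Ac2O, pyridine and cat. DMAP at 0 °C give 11.

**Second: step 7.** The olefin is deactivated by the allylic acetate, the C13 acetate may take part in the opening, and the face of attack decides C15. The fallback sets out from 11 and returns at 13, skipping 12, and it swaps the ionic addition for a radical Markovnikov hydration.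
- Mn(dpm)3 (cat.), PhSiH3, O2, i-PrOH, then P(OEt)3, gives the C15 tertiary alcohols.
- The (15S) tertiary alcohol F4 is separated by chromatography.
- F4 is acetylated (Ac2O, Et3N, DMAP, 40 °C) to 13.

**Third: step 10.** The triflate is tetrasubstituted, electron-rich and flanked by the quaternary C12, so transmetalation of a bulky B-alkyl group may lose out to triflate hydrolysis. The fallback sets out from 14 and returns at 17, and it uses a slim sp-carbon nucleophile instead.
- Propargylamine and ethyl formate give N-(prop-2-yn-1-yl)formamide F5.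
- F5 is joined to 14 by Sonogashira coupling (Pd(PPh3)4, CuI, Et3N, DMF) to give the conjugated enyne silyl enol ether F6.
- Hydrogenation (H2, Pd/C, EtOAc) saturates the alkyne but not the tetrasubstituted silyl enol ether and gives 17.

## Further compounds

F1 | step 6 | (E)-3-methyl-1-(trimethylsilyloxy)buta-1,3-diene | C[Si](C)(C)O/C=C/C(C)=C
F2 | step 6 | C13 trimethylsilyl ether adduct | C[Si](C)(C)O[C@H]1C=C(C)C[C@H]2C[C@H](O[Si](C)(C)C(C)(C)C)C(=O)[C@]21CCCCl
F3 | step 6 | C13 alcohol | O[C@H]1C=C(C)C[C@H]2C[C@H](O[Si](C)(C)C(C)(C)C)C(=O)[C@]21CCCCl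
F4 | step 7 | (15S) tertiary alcohol | CC(=O)O[C@H]1C[C@@](C)(O)C[C@H]2C[C@H](O[Si](C)(C)C(C)(C)C)C(=O)[C@]21CCCCl
F5 | step 10 | N-(prop-2-yn-1-yl)formamide | C#CCNC=O
F6 | step 10 | conjugated enyne silyl enol ether | CC(=O)O[C@H]1C[C@@](C)(OC(C)=O)C[C@H]2CC(O[Si](C)(C)C(C)(C)C)=C(C#CCNC=O)[C@]21CCCCl
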